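**Retrosynthetic overview**

1. Ring A (C1'–C6') is the only ring to be built. Its C3'(prenyl)–C4'(O)–C5'(prenyl) segment is a symmetric ketone with the same prenyl-bearing carbon on each side, and C6'–C1'–C2' is the three-carbon unit of an acrylate whose α-carbon (C1') can carry sulfur. Ring B arrives intact.
2. Target ⇒ (O–Si cleavage on ring B) ⇒ non-aromatic ring A: a cyclohexane-1,3-dione with phenylsulfanyl and the acyl chain on C1'. In the forward sense, sulfoxide elimination across C1'–C6' and enolization make the arene.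
3. C1'–C(=O) ⇒ dianion of 2,4-diprenyl-6-(phenylsulfanyl)cyclohexane-1,3-dione plus the N-methoxy-N-methylamide of O-silylated 3-(4-hydroxyphenyl)propanoic acid.
4. C5'–C6' and C2'–C3' ⇒ Michael–Claisen (3+3) annulation of 2,10-dimethylundeca-2,9-dien-6-one with methyl 2-(phenylsulfanyl)acrylate, which closes ring A.
5. Ketone ⇐ homoprenyl Grignard reagent plus ethyl formate, then oxidation; acrylate ⇐ methyl 2-(phenylsulfanyl)acetate by Mannich methylenation.

Key step: step 4

Assumption: compounds 10, 11 and 15 to 17 are carried as mixtures of diastereomers and enol tautomers; this is harmless because every stereocentre becomes an sp2 carbon when ring A aromatizes in step 8, and the target has none.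

**Route**

Step 1
Reactants: 1 5-bromo-2-methylpent-2-ene
Product: 4 2,10-dimethylundeca-2,9-dien-6-ol, via (4-methylpent-3-en-1-yl)magnesium bromide 2 (not isolated), via 5-methylhex-4-enal 3 (not isolated)
Conditions: Mg (1.1 equiv), cat. I2, THF, 40 °C; HCO2Et (0.45 equiv), 0 °C to rt; then cold 1 M HCl
Reagents that add atoms: ethyl formate, CCOC=O
Why: Double Grignard addition to a formate ester, in which the first addition releases aldehyde 3 and this, being more electrophilic than the formate, takes up the second equivalent of the stable primary homoallylic reagent 2 to give the symmetric secondary alcohol.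

Step 2
Reactants: 4 2,10-dimethylundeca-2,9-dien-6-ol
Product: 5 2,10-dimethylundeca-2,9-dien-6-one
Conditions: Dess–Martin periodinane (1.2 equiv), CH2Cl2, 0 °C to rt
Reagents that add atoms: none
Why: Dess–Martin oxidation of an unhindered secondary alcohol, to which the two trisubstituted alkenes are inert.

Step 3
Reactants: 6 methyl 2-(phenylsulfanyl)acetate
Product: 9 methyl 2-(phenylsulfanyl)prop-2-enoate, via Mannich base 7 (not isolated), via methiodide 8 (not isolated)
Conditions: LiN(SiMe3)2 (1.05 equiv), THF, −78 °C; CH2=NMe2+ I− (1.2 equiv), −78 °C to rt; MeI (3 equiv), MeOH, rt; aq NaHCO3/CH2Cl2, rt; product kept cold and used at once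
Reagents that add atoms: N,N-dimethylmethyleneiminium iodide (Eschenmoser's salt), C=[N+](C)C.[I-]
Why: Mannich methylenation, in which the ester enolate is aminomethylated by the iminium salt, the amine is quaternized, and trimethylamine leaves by an E1cB elimination made easy by the α-hydrogen that ester and sulfur acidify.

Step 4
Reactants: 5 2,10-dimethylundeca-2,9-dien-6-one, 9 methyl 2-(phenylsulfanyl)prop-2-enoate
Product: 11 2,4-bis(3-methylbut-2-en-1-yl)-6-(phenylsulfanyl)cyclohexane-1,3-dione, via Michael adduct 10 (not isolated)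
Conditions: KOtBu (2.2 equiv), 5 (1.2 equiv), THF, −10 °C; 9 (1.0 equiv) added over 2 h; −10 °C to rt; then 1 M HCl to pH 3
Reagents that add atoms: none
Why: KOtBu reversibly enolizes 5, whose α-carbon (the future C5') adds to the unsubstituted terminus of 9 (C6') to give the sulfur-stabilized ester enolate of 10; proton exchange through tBuOH then places the charge on the other α-carbon (C3'), which attacks the ester carbonyl (C2'), expels methoxide and leaves a 2-alkyl-1,3-dione whose irreversible deprotonation pulls the preceding equilibria forward. The closest known reaction is the consecutive Michael–Claisen annulation of dialkyl ketones with acrylate esters under KOtBu; an α-sulfanyl acrylate has not been tried as the partner, but it should be a better acceptor than methyl acrylate, and its ester stays open to Claisen attack whenever the adduct is protonated at C1'. Ring A (C1' to C6'), the only ring formed, closes in a 6-(enolexo)-exo-trig Claisen (Dieckmann-type) mode. The centres at C1' and C5' (C3' is enolized) are not controlled and need not be, since all become sp2 carbons in step 8. The step needs exactly one Michael addition followed by C-acylation: the symmetry of 5 makes its two α-carbons interchangeable so that only one dione can arise, slow addition of 9 to an excess of ketone enolate keeps the stabilized adduct enolate from adding to a second acrylate, closure from C5' would give a four-membered ring, and O-acylation to an enol lactone is reversed by alkoxide.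

Step 5
Reactants: 12 3-(4-hydroxyphenyl)propanoic acid
Product: 13 3-(4-hydroxyphenyl)-N-methoxy-N-methylpropanamide
Conditions: MeNHOMe·HCl (1.2 equiv), EDC·HCl (1.2 equiv), N-methylmorpholine (2.5 equiv), CH2Cl2, 0 °C to rt
Reagents that add atoms: N,O-dimethylhydroxylamine hydrochloride, CNOC.Cl
Why: Carbodiimide amide coupling, in which the amine outcompetes the weakly nucleophilic free phenol for the O-acylisourea.

Step 6
Reactants: 13 3-(4-hydroxyphenyl)-N-methoxy-N-methylpropanamide
Product: 14 3-[4-(tert-butyldimethylsilyloxy)phenyl]-N-methoxy-N-methylpropanamide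
Conditions: TBSCl (1.2 equiv), imidazole (2.5 equiv), DMF, rt
Reagents that add atoms: tert-butyldimethylsilyl chloride, CC(C)(C)[Si](C)(C)Cl
Why: Imidazole-mediated silylation of a phenol, which removes the acidic hydrogen that would otherwise quench the dianion of step 7.

Step 7
Reactants: 11 2,4-bis(3-methylbut-2-en-1-yl)-6-(phenylsulfanyl)cyclohexane-1,3-dione, 14 3-[4-(tert-butyldimethylsilyloxy)phenyl]-N-methoxy-N-methylpropanamide
Product: 16 6-{3-[4-(tert-butyldimethylsilyloxy)phenyl]propanoyl}-2,4-bis(3-methylbut-2-en-1-yl)-6-(phenylsulfanyl)cyclohexane-1,3-dione, via lithium hemiaminal 15 (not isolated)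
Conditions: LiN(iPr)2 (2.05 equiv), THF/DMPU, −78 to 0 °C; 14 (1.1 equiv), −78 to 0 °C; then cold 1 M HCl
Reagents that add atoms: none
Why: γ-Acylation of a 1,3-dicarbonyl dianion with a Weinreb amide, in which the first equivalent of base makes the unreactive dione enolate, the second removes the C1' hydrogen (acidified by both the C2' carbonyl and sulfur, whereas the C5' hydrogen has only a carbonyl), and this carbanion alone adds to the amide to give the chelated adduct 15, which resists over-addition and cleavage until the acidic work-up.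

Step 8
Reactants: 16 6-{3-[4-(tert-butyldimethylsilyloxy)phenyl]propanoyl}-2,4-bis(3-methylbut-2-en-1-yl)-6-(phenylsulfanyl)cyclohexane-1,3-dione
Product: 18 3-[4-(tert-butyldimethylsilyloxy)phenyl]-1-[2,4-dihydroxy-3,5-bis(3-methylbut-2-en-1-yl)phenyl]propan-1-one, via sulfoxide 17 (not isolated)
Conditions: mCPBA (1.0 equiv), CH2Cl2, −78 °C; then −78 °C to rt
Reagents that add atoms: none
Why: Sulfide oxidation followed by thermal syn-elimination of the sulfoxide (dehydrosulfenylation), which can only take a hydrogen from C6' because C1' has no other β-hydrogen, so that the C1'=C6' ene-dione formed is the keto tautomer of 18 and enolizes at C3' and C5' to the aromatic ring A without any oxidant that would cyclize ortho-prenyl phenols.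

Step 9
Reactants: 18 3-[4-(tert-butyldimethylsilyloxy)phenyl]-1-[2,4-dihydroxy-3,5-bis(3-methylbut-2-en-1-yl)phenyl]propan-1-one
Product: 19 gancaonin J, 1-[2,4-dihydroxy-3,5-bis(3-methylbut-2-en-1-yl)phenyl]-3-(4-hydroxyphenyl)propan-1-one
Conditions: Bu4NF (2.2 equiv), AcOH (2.2 equiv), THF, 0 °C to rt
Reagents that add atoms: none
Why: Fluoride cleavage of an aryl silyl ether, buffered with acetic acid so that the acidic ring A phenols stay protonated and the prenyl groups see neither strong base nor strong acid.

**Compound list**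

1 | 5-bromo-2-methylpent-2-ene | CC(C)=CCCBr | starting material
2 | (4-methylpent-3-en-1-yl)magnesium bromide (formed in the flask) | CC(C)=CCC[Mg]Br | intermediate
3 | 5-methylhex-4-enal (formed in the flask) | CC(C)=CCCC=O | intermediate
4 | 2,10-dimethylundeca-2,9-dien-6-ol | CC(C)=CCCC(O)CCC=C(C)C | intermediate
5 | 2,10-dimethylundeca-2,9-dien-6-one | CC(C)=CCCC(=O)CCC=C(C)C | intermediate
6 | methyl 2-(phenylsulfanyl)acetate | COC(=O)CSc1ccccc1 | starting material
7 | methyl 3-(dimethylamino)-2-(phenylsulfanyl)propanoate (racemic Mannich base, formed in the flask) | COC(=O)C(CN(C)C)Sc1ccccc1 | intermediate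
8 | [3-methoxy-3-oxo-2-(phenylsulfanyl)propyl]trimethylammonium iodide (racemic, formed in the flask) | COC(=O)C(C[N+](C)(C)C)Sc1ccccc1.[I-] | intermediate
9 | methyl 2-(phenylsulfanyl)prop-2-enoate | C=C(Sc1ccccc1)C(=O)OC | intermediate
10 | methyl 9-methyl-4-(3-methylbut-2-en-1-yl)-5-oxo-2-(phenylsulfanyl)dec-8-enoate (Michael adduct, present as its potassium enolate, diastereomer mixture, formed in the flask) | COC(=O)C(Sc1ccccc1)CC(CC=C(C)C)C(=O)CCC=C(C)C | intermediate
11 | 2,4-bis(3-methylbut-2-en-1-yl)-6-(phenylsulfanyl)cyclohexane-1,3-dione (mixture of diastereomers and enol tautomers) | CC(C)=CCC1CC(Sc2ccccc2)C(=O)C(CC=C(C)C)C1=O | intermediate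
12 | 3-(4-hydroxyphenyl)propanoic acid | O=C(O)CCc1ccc(O)cc1 | starting material
13 | 3-(4-hydroxyphenyl)-N-methoxy-N-methylpropanamide | CON(C)C(=O)CCc1ccc(O)cc1 | intermediate
14 | 3-[4-(tert-butyldimethylsilyloxy)phenyl]-N-methoxy-N-methylpropanamide | CON(C)C(=O)CCc1ccc(O[Si](C)(C)C(C)(C)C)cc1 | intermediate
15 | dilithium salt of the tetrahedral adduct of C6 of 11 to the amide carbonyl of 14: C6 bears phenylsulfanyl and C(O−)(NMeOMe)CH2CH2Ar, the ring dione is present as its enolate (diastereomer mixture, formed in the flask) | [Li+].[Li+].CC(C)=CCC1CC(Sc2ccccc2)(C([O-])(CCc2ccc(O[Si](C)(C)C(C)(C)C)cc2)N(C)OC)C(=O)C(CC=C(C)C)=C1[O-] | intermediate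
16 | 6-{3-[4-(tert-butyldimethylsilyloxy)phenyl]propanoyl}-2,4-bis(3-methylbut-2-en-1-yl)-6-(phenylsulfanyl)cyclohexane-1,3-dione (mixture of diastereomers and enol tautomers) | CC(C)=CCC1CC(Sc2ccccc2)(C(=O)CCc2ccc(O[Si](C)(C)C(C)(C)C)cc2)C(=O)C(CC=C(C)C)C1=O | intermediate
17 | 6-{3-[4-(tert-butyldimethylsilyloxy)phenyl]propanoyl}-2,4-bis(3-methylbut-2-en-1-yl)-6-(phenylsulfinyl)cyclohexane-1,3-dione (sulfoxide of 16, diastereomer mixture, formed in the flask) | CC(C)=CCC1CC(S(=O)c2ccccc2)(C(=O)CCc2ccc(O[Si](C)(C)C(C)(C)C)cc2)C(=O)C(CC=C(C)C)C1=O | intermediate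
18 | 3-[4-(tert-butyldimethylsilyloxy)phenyl]-1-[2,4-dihydroxy-3,5-bis(3-methylbut-2-en-1-yl)phenyl]propan-1-one | CC(C)=CCc1cc(C(=O)CCc2ccc(O[Si](C)(C)C(C)(C)C)cc2)c(O)c(CC=C(C)C)c1O | intermediate
19 | gancaonin J, 1-[2,4-dihydroxy-3,5-bis(3-methylbut-2-en-1-yl)phenyl]-3-(4-hydroxyphenyl)propan-1-one (no stereocentres) | CC(C)=CCc1cc(C(=O)CCc2ccc(O)cc2)c(O)c(CC=C(C)C)c1O | target

**Step count**

Total step count: 9. Longest linear sequence: 6 steps (steps 1, 2, 4, 7, 8, 9).

**Steps most likely to fail**

Step 4. The captodative acrylate may oligomerize under alkoxide, or the stabilized adduct enolate may add to a second acrylate. The sequence may also stall at the Michael adduct, because the ester sits mostly as its sulfur-stabilized enolate and is then a poor electrophile for the Claisen closure. The fallback sets out from 5 and comes back at 11, and it brings sulfur in after the ring is made. Ketone 5 and methyl acrylate under KOtBu in THF, the established form of this annulation, should give methyl 9-methyl-4-(3-methylbut-2-en-1-yl)-5-oxodec-8-enoate F1 in the flask and from it 2,4-bis(3-methylbut-2-en-1-yl)cyclohexane-1,3-dione F2. The dianion of F2 (LiN(iPr)2, 2.1 equiv, THF/DMPU, −78 °C) forms kinetically at the unsubstituted ring methylene and is sulfenylated there with PhSSPh to give 11.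

Step 7. The tertiary, sulfur-stabilized carbanion may add to the amide carbonyl only slowly or reversibly. Proton transfer to the amide or deprotonation at C5' would return starting material or give the wrong acylation site. The fallback sets out from 11 and comes back at the target 19, with acylation moved to the aromatic stage under non-acidic conditions:
- NaIO4 in aqueous MeOH should oxidize the α-keto sulfide to 2,4-bis(3-methylbut-2-en-1-yl)-6-(phenylsulfinyl)cyclohexane-1,3-dione F3.
- Warming in toluene over CaCO3 eliminates toward C6' and, after enolization, gives 2,4-bis(3-methylbut-2-en-1-yl)benzene-1,3-diol F4.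
- NaH and MeOCH2Cl give 1,3-bis(methoxymethoxy)-2,4-bis(3-methylbut-2-en-1-yl)benzene F5.
- nBuLi/TMEDA lithiates the only ring position ortho to an acetal oxygen (C1') by directed ortho-metalation, giving [2,4-bis(methoxymethoxy)-3,5-bis(3-methylbut-2-en-1-yl)phenyl]lithium F6.
- Addition to 14 gives lithium 1-[2,4-bis(methoxymethoxy)-3,5-bis(3-methylbut-2-en-1-yl)phenyl]-3-[4-(tert-butyldimethylsilyloxy)phenyl]-1-[methoxy(methyl)amino]propan-1-olate F7, and on work-up 1-[2,4-bis(methoxymethoxy)-3,5-bis(3-methylbut-2-en-1-yl)phenyl]-3-[4-(tert-butyldimethylsilyloxy)phenyl]propan-1-one F8.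
- HCl in MeOH at rt removes both acetals and the silyl ether to give 19.

Step 8. The peracid may attack the prenyl double bonds or the enolized dione before the hindered, electron-poor sulfide reacts, or it may over-oxidize sulfur to the sulfone, which cannot eliminate. The fallback sets out from 5 and comes back at 18. It replaces sulfur by selenium, which is oxidized by periodate without touching alkenes and eliminates below room temperature:
- 5 is annulated with methyl acrylate to 2,4-bis(3-methylbut-2-en-1-yl)cyclohexane-1,3-dione F2 as in the first fallback.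
- The dianion of F2 is selenenylated with PhSeBr at the unsubstituted methylene to give 2,4-bis(3-methylbut-2-en-1-yl)-6-(phenylselanyl)cyclohexane-1,3-dione F9.
- A second dianion, now at the selenium-bearing carbon, adds to 14 to give the dilithium tetrahedral adduct of the C6 carbanion of the selenide to the amide F10. Acidic work-up gives 6-{3-[4-(tert-butyldimethylsilyloxy)phenyl]propanoyl}-2,4-bis(3-methylbut-2-en-1-yl)-6-(phenylselanyl)cyclohexane-1,3-dione F11.
- NaIO4/NaHCO3 in aqueous THF at 0 °C gives the selenoxide 6-{3-[4-(tert-butyldimethylsilyloxy)phenyl]propanoyl}-2,4-bis(3-methylbut-2-en-1-yl)-6-(phenylseleninyl)cyclohexane-1,3-dione F12, whose syn-elimination toward C6' and enolization give 18.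

**Further compounds**

F1 | step 4 | methyl 9-methyl-4-(3-methylbut-2-en-1-yl)-5-oxodec-8-enoate | COC(=O)CCC(CC=C(C)C)C(=O)CCC=C(C)C
F2 | step 4 | 2,4-bis(3-methylbut-2-en-1-yl)cyclohexane-1,3-dione | CC(C)=CCC1CCC(=O)C(CC=C(C)C)C1=O
F3 | step 7 | 2,4-bis(3-methylbut-2-en-1-yl)-6-(phenylsulfinyl)cyclohexane-1,3-dione | CC(C)=CCC1CC(S(=O)c2ccccc2)C(=O)C(CC=C(C)C)C1=O
F4 | step 7 | 2,4-bis(3-methylbut-2-en-1-yl)benzene-1,3-diol | CC(C)=CCc1ccc(O)c(CC=C(C)C)c1O
F5 | step 7 | 1,3-bis(methoxymethoxy)-2,4-bis(3-methylbut-2-en-1-yl)benzene | COCOc1ccc(CC=C(C)C)c(OCOC)c1CC=C(C)C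
F6 | step 7 | [2,4-bis(methoxymethoxy)-3,5-bis(3-methylbut-2-en-1-yl)phenyl]lithium | [Li]c1cc(CC=C(C)C)c(OCOC)c(CC=C(C)C)c1OCOC
F7 | step 7 | lithium 1-[2,4-bis(methoxymethoxy)-3,5-bis(3-methylbut-2-en-1-yl)phenyl]-3-[4-(tert-butyldimethylsilyloxy)phenyl]-1-[methoxy(methyl)amino]propan-1-olate | [Li+].[O-]C(CCc1ccc(O[Si](C)(C)C(C)(C)C)cc1)(N(C)OC)c1cc(CC=C(C)C)c(OCOC)c(CC=C(C)C)c1OCOC
F8 | step 7 | 1-[2,4-bis(methoxymethoxy)-3,5-bis(3-methylbut-2-en-1-yl)phenyl]-3-[4-(tert-butyldimethylsilyloxy)phenyl]propan-1-one | COCOc1c(CC=C(C)C)cc(C(=O)CCc2ccc(O[Si](C)(C)C(C)(C)C)cc2)c(OCOC)c1CC=C(C)C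
F9 | step 8 | 2,4-bis(3-methylbut-2-en-1-yl)-6-(phenylselanyl)cyclohexane-1,3-dione | CC(C)=CCC1CC([Se]c2ccccc2)C(=O)C(CC=C(C)C)C1=O
F10 | step 8 | dilithium tetrahedral adduct of the C6 carbanion of the selenide to the amide (C6 bears phenylselanyl and C(O−)(NMeOMe)CH2CH2Ar, ring dione as its enolate) | [Li+].[Li+].CC(C)=CCC1CC([Se]c2ccccc2)(C([O-])(CCc2ccc(O[Si](C)(C)C(C)(C)C)cc2)N(C)OC)C(=O)C(CC=C(C)C)=C1[O-]
F11 | step 8 | 6-{3-[4-(tert-butyldimethylsilyloxy)phenyl]propanoyl}-2,4-bis(3-methylbut-2-en-1-yl)-6-(phenylselanyl)cyclohexane-1,3-dione | CC(C)=CCC1CC([Se]c2ccccc2)(C(=O)CCc2ccc(O[Si](C)(C)C(C)(C)C)cc2)C(=O)C(CC=C(C)C)C1=O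
F12 | step 8 | 6-{3-[4-(tert-butyldimethylsilyloxy)phenyl]propanoyl}-2,4-bis(3-methylbut-2-en-1-yl)-6-(phenylseleninyl)cyclohexane-1,3-dione | CC(C)=CCC1CC([Se](=O)c2ccccc2)(C(=O)CCc2ccc(O[Si](C)(C)C(C)(C)C)cc2)C(=O)C(CC=C(C)C)C1=O
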